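**Plan**

1. Numbering: C1 quaternary fusion carbon (CH3), C2 (OAc), C3, C4 (OH, isopropyl), C5 fusion CH, C6 (O-aroyl), C7, C8(CH3)=C9, C10; β is the face of the C1 methyl. Enabling feature: in the seven-membered ring C6 bears oxygen, C7 is a lone CH2 between C6 and C8=C9, and C10 ends on the quaternary C1 next to C5. With C5=C6 as an enol this is a cyclohepta-1,4-diene, the product pattern of a cis-divinylcyclopropane rearrangement; the ring C1–C5 with C4(OH)(iPr) is a ring-contracted terpinen-4-ol.
2. Cuts, in order: the C6 and C2 esters; C1–C10 (Cope) together with C6–C7 and C7–C8 (CH2 onto a C6=C8 silyl enol ether); the C6–C8 side-chain bond (allenylzinc plus C6 aldehyde); C1–C5 (aldol), back to the terpene cyclohexene.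
3. Forward: the cyclopentene first (ozonolysis–aldol ring contraction), then the C6 side chain and an O4–Si–O6 tether, then the seven-membered ring by cyclopropanation and [3,3] shift; the esters last.
4. Stereochemistry: C4 from the chiral pool; C2 by hydroxyl-directed reduction before ring contraction; C1 relayed from C4 through the tether in the key step; C5 by equilibration of a chelated alkoxide–dienolate; C6 by hydroxyl-directed reduction.

Key step: step 11

Remark: commercial (S)-(+)-terpinen-4-ol is taken as enantiopure (material of lower optical purity would be upgraded by recrystallising diol 4); TBS = tert-butyldimethylsilyl, TMS = trimethylsilyl.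

**Route**

Step 1
Reactants: 1 (S)-terpinen-4-ol
Product: 2 (1R)-4-methyl-1-(propan-2-yl)cyclohex-4-ene-1,3-diol (both C3 epimers)
Conditions: SeO2 (0.5 equiv), t-BuOOH (2 equiv), CH2Cl2, 0 °C to rt
Reagents that add atoms: tert-butyl hydroperoxide, CC(C)(C)OO (oxygen carried by catalytic selenium dioxide, O=[Se]=O)
Why: Riley allylic oxidation (ene reaction, then [2,3]-sigmatropic shift) hydroxylates the ring CH2 at the more substituted alkene end and returns the double bond to its place, so no symmetric allyl radical or cation can scramble the carbinol stereocentre; the new centre is not controlled and is erased in step 2.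

Step 2
Reactants: 2 allylic diol (epimer mixture)
Product: 3 (5R)-5-hydroxy-2-methyl-5-(propan-2-yl)cyclohex-2-en-1-one
Conditions: MnO2 (excess), CH2Cl2, rt
Reagents that add atoms: none
Why: Chemoselective MnO2 oxidation of the allylic secondary alcohol; the tertiary alcohol is inert and the neutral medium avoids dehydration of the β-hydroxy enone.

Step 3
Reactants: 3 hydroxy enone
Product: 4 (1R,3S)-4-methyl-1-(propan-2-yl)cyclohex-4-ene-1,3-diol (trans-diol)
Conditions: Me4NBH(OAc)3, MeCN/AcOH (1:1), −30 to −20 °C
Reagents that add atoms: none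
Why: Evans–Saksena reduction: the axial tertiary hydroxyl (isopropyl equatorial) binds the borohydride and delivers hydride to the carbonyl face it occupies, so 1,2-reduction should give the trans 1,3-diol, which sets C2 of the target.

Step 4
Reactants: 4 trans-diol
Product: 6 bis-silyl ether of 4 (TBS on the secondary oxygen; TMS on the tertiary oxygen), via mono-TBS ether 5 (not isolated)
Conditions: TBSCl (1.1 equiv), imidazole, DMF, 0 °C to rt; then TMSCl, rt
Reagents that add atoms: tert-butyldimethylsilyl chloride, CC(C)(C)[Si](C)(C)Cl; trimethylsilyl chloride, C[Si](C)(C)Cl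
Why: Silylation graded by hindrance: TBSCl takes only the secondary allylic hydroxyl, and the small TMS group then caps the tertiary one so that it cannot leave by β-elimination during the ring contraction.

Step 5
Reactants: 6 bis-silyl ether
Product: 8 (3S,5S)-5-[(tert-butyldimethylsilyl)oxy]-6-oxo-3-(propan-2-yl)-3-[(trimethylsilyl)oxy]heptanal, via ozonide 7 (not isolated)
Conditions: O3, CH2Cl2, −78 °C; then PPh3, −78 °C to rt
Reagents that add atoms: ozone, O=[O+][O-]
Why: Ozonolysis with reductive work-up cleaves the only alkene to the 1,6-keto aldehyde; silyl ethers are inert.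

Step 6
Reactants: 8 keto aldehyde
Product: 10 (3S,5R)-3-[(tert-butyldimethylsilyl)oxy]-2-methyl-5-(propan-2-yl)-5-[(trimethylsilyl)oxy]cyclopent-1-ene-1-carbaldehyde, via β-hydroxy aldehyde 9 (not isolated)
Conditions: piperidine (0.2 equiv), AcOH (0.2 equiv), PhMe, 4 Å MS, rt to 40 °C
Reagents that add atoms: none
Why: Amine/acid-catalysed intramolecular aldol condensation: the aldehyde enamine carbon (C5) adds to the methyl ketone (C1) in a 5-exo closure and the free tertiary aldol hydroxyl leaves as water while the silylated C4 oxygen stays; short exposure limits epimerisation at the α-silyloxy centre C2.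

Step 7
Reactants: 10 cyclopentene carbaldehyde; 11 3-bromobut-1-yne (racemic)
Product: 13 1-[(3S,5R)-3-(TBS-oxy)-5-hydroxy-2-methyl-5-(propan-2-yl)cyclopent-1-en-1-yl]-2-methylbut-3-yn-1-ol (epimers at both new centres), via TMS-protected adduct 12 (not isolated)
Conditions: Zn dust, THF, 0 °C to rt, aq. NH4Cl work-up; then K2CO3, MeOH, 0 °C
Reagents that add atoms: 3-bromobut-1-yne, CC(Br)C#C
Why: Zinc Barbier propargylation: the allenylzinc adds to the aldehyde by SE2′ to give the α-methyl homopropargylic alcohol (both new centres are removed later), and mild methanolysis then cleaves only the trimethylsilyl ether.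

Step 8
Reactants: 13 alkynyl diol
Product: 14 1-[(3S,5R)-3-(TBS-oxy)-5-hydroxy-2-methyl-5-(propan-2-yl)cyclopent-1-en-1-yl]-2-methylbut-3-yn-1-one (C8 epimers)
Conditions: Dess–Martin periodinane, pyridine, CH2Cl2, 0 °C to rt
Reagents that add atoms: none
Why: Dess–Martin oxidation of the secondary alcohol; the tertiary alcohol is inert and the buffered medium should keep the β,γ-alkynyl ketone from isomerising to the allenyl ketone.

Step 9
Reactants: 14 alkynyl hydroxy ketone; 15 diisopropylsilyl bis(trifluoromethanesulfonate)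
Product: 17 cyclic O4,O6-diisopropylsilylene enol ether with C6=C8 (methyl on C8 cis to O6; ethynyl cis to C5; 2α-OTBS; C1=C5), via silyl triflate 16 (not isolated)
Conditions: iPr2Si(OTf)2, 2,6-lutidine, CH2Cl2, −78 to 0 °C; then Et3N, −78 to 0 °C
Reagents that add atoms: diisopropylsilyl bis(trifluoromethanesulfonate), CC(C)[Si](OS(=O)(=O)C(F)(F)F)(OS(=O)(=O)C(F)(F)F)C(C)C
Why: Soft enolisation by a tethered silyl triflate: O4 is silylated first, the second Si–OTf activates the ketone intramolecularly and the amine removes the only α-hydrogen (C8–H, propargylic), closing the six-membered dioxasiline; the crowded site on C8 next to ring carbon C5 should be taken by the slim ethynyl group and the open site next to O6 by methyl, which is the geometry a cis-divinylcyclopropane needs.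

Step 10
Reactants: 17 siloxy enyne
Product: 18 cyclic O4,O6-diisopropylsilylene trienol ether (C1=C5, C6=C8, C9=C10; vinyl cis to C5)
Conditions: H2 (1 atm), Lindlar catalyst, quinoline, EtOAc/hexane, rt
Reagents that add atoms: none
Why: Lindlar semihydrogenation reduces only the terminal alkyne to the vinyl group; the tetrasubstituted enol ether and cyclopentene are inert to the poisoned catalyst.

Step 11
Reactants: 18 trienol ether; 19 diiodomethane
Product: 21 hydroazulene C5=C6 silylene enol ether (C1 methyl β; C8=C9), via siloxy divinylcyclopropane 20 (not isolated)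
Conditions: Et2Zn (3 equiv), CH2I2 (3 equiv), PhMe, −20 to 0 °C; pyridine; then 90 °C
Reagents that add atoms: diiodomethane, ICI
Why: In the Furukawa-modified Simmons–Smith reaction the electrophilic zinc carbenoid adds CH2 (C7) concertedly to the most electron-rich alkene, the silyl enol ether C6=C8, forming C6–C7 and C7–C8 with retention of alkene geometry, so the cyclopentenyl and vinyl groups are cis on cyclopropane 20. On warming, 20 undergoes the cis-divinylcyclopropane–cycloheptadiene [3,3] shift through the endo boat transition state: C6–C8 breaks, C1–C10 forms and the seven-membered ring closes pericyclically, leaving C5=C6 (enol ether) and C8=C9, both cis in the ring. The closest known reactions are cyclopropanation of siloxydienes at the enol ether double bond and the thermal rearrangement of 1-siloxy-1,2-divinylcyclopropanes. The new quaternary centre C1 is controlled by C4 through the tether: the dioxasiline holds O6 next to C4 and turns the α face of the enol ether against the α isopropyl group, so CH2 should enter from the β face, C8 then lies under the cyclopentene and C10 bonds to the α face of C1. The step needs chemoselectivity for the enol ether over the vinyl and cyclopentene alkenes (siloxy donor), facial selectivity (isopropyl shielding plus tether) and a concerted shift at a fully substituted terminus, which the tether helps by fixing the cyclopentenyl arm in the reactive orientation while pyridine ties up zinc iodide before heating.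

Step 12
Reactants: 21 hydroazulene silylene enol ether
Product: 22 2α-TBS-oxy-4β-hydroxydauc-8-en-6-one as a C5 epimer mixture
Conditions: HF·pyridine, pyridine, THF, 0 °C
Reagents that add atoms: none
Why: Buffered fluoride cleavage of the silyl enol ether and the Si–O4 bond frees the β-hydroxy ketone while the hindered secondary TBS ether stays; C-protonation is expected largely from the open β face (cis fusion), so the mixture is carried on and corrected in step 13.

Step 13
Reactants: 22 hydroxy ketone (C5 mixture)
Product: 24 2α-TBS-oxy-4β-hydroxy-5α-H-dauc-8-en-6-one (trans ring fusion), via dilithium alkoxide dienolate 23 (not isolated)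
Conditions: LDA (2.1 equiv), THF, −78 °C; t-BuOH (0.1 equiv), −78 to −10 °C; AcOH, −78 °C
Reagents that add atoms: none
Why: Enolate equilibration followed by kinetic protonation: LDA forms the alkoxide and the C6=C7 dienolate, the catalytic alcohol shuttles protons so that C5 epimerises through the minor C5 enolate while the acidic C7 position stays masked, the dianion should settle in the epimer that allows an O4–Li–O6 chelate (C6 cis to O4, anti to isopropyl), and protonation of the dienolate at its α-carbon C7 returns the skipped C8=C9 alkene.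

Step 14
Reactants: 24 trans-fused hydroxy ketone
Product: 25 2α-TBS-oxydauc-8-ene-4β,6α-diol
Conditions: Me4NBH(OAc)3, MeCN/AcOH (1:1), −30 to −10 °C
Reagents that add atoms: none
Why: Evans–Saksena reduction: the 4β-hydroxyl, cis to C6 on the cyclopentane, delivers hydride to the β face of the C6 carbonyl and should give the 6α-alcohol, overriding the angular methyl that would steer free hydride to the α face.

Step 15
Reactants: 25 diol; 26 4-acetoxybenzoyl chloride
Product: 27 6α-(4-acetoxybenzoyloxy)-2α-TBS-oxydauc-8-en-4β-ol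
Conditions: pyridine, DMAP (cat.), CH2Cl2, 0 °C to rt
Reagents that add atoms: 4-acetoxybenzoyl chloride, CC(=O)Oc1ccc(cc1)C(Cl)=O
Why: DMAP-catalysed acylation of the only secondary hydroxyl by the acid chloride; the tertiary hydroxyl does not react.

Step 16
Reactants: 27 silyl ether ester
Product: 28 6α-(4-acetoxybenzoyloxy)dauc-8-ene-2α,4β-diol
Conditions: HF·pyridine, pyridine, THF, 0 °C to rt
Reagents that add atoms: none
Why: Fluoride desilylation in a buffered acidic medium removes the TBS ether and leaves the aryl acetate, the benzoate ester and the tertiary alcohol intact.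

Step 17
Reactants: 28 diol ester; 29 acetic anhydride
Product: 30 2α-acetoxy-6α-(4-acetoxybenzoyloxy)dauc-8-en-4β-ol
Conditions: Ac2O, pyridine, DMAP (cat.), CH2Cl2, 0 °C to rt
Reagents that add atoms: acetic anhydride, CC(=O)OC(C)=O
Why: DMAP-catalysed acetylation of the secondary C2 hydroxyl; the tertiary C4 hydroxyl is inert under these conditions.

Step 18
Reactants: 30 phenol-protected precursor
Product: 31 CNP0275279.1, (1R,2S,4R,5S,6S)-2α-acetoxy-6α-(4-hydroxybenzoyloxy)dauc-8-en-4β-ol
Conditions: pyrrolidine (3 equiv), CH2Cl2, 0 °C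
Reagents that add atoms: none
Why: Chemoselective aminolysis: the phenolic acetate is a far better acyl donor than the hindered alkyl acetate or the benzoate ester, so pyrrolidine should free only the phenol.

**Compound list**

1 | (S)-terpinen-4-ol | CC1=CC[C@](O)(C(C)C)CC1 | starting material
2 | (1R)-4-methyl-1-(propan-2-yl)cyclohex-4-ene-1,3-diol, C3 epimers | CC1=CC[C@](O)(C(C)C)CC1O | intermediate
3 | (5R)-5-hydroxy-2-methyl-5-(propan-2-yl)cyclohex-2-en-1-one | CC1=CC[C@](O)(C(C)C)CC1=O | intermediate
4 | (1R,3S)-4-methyl-1-(propan-2-yl)cyclohex-4-ene-1,3-diol | CC1=CC[C@](O)(C(C)C)C[C@@H]1O | intermediate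
5 | (1R,5S)-5-(TBS-oxy)-4-methyl-1-(propan-2-yl)cyclohex-3-en-1-ol | CC1=CC[C@](O)(C(C)C)C[C@@H]1O[Si](C)(C)C(C)(C)C | intermediate (not isolated)
6 | (1S,5R)-1-(TBS-oxy)-2-methyl-5-(propan-2-yl)-5-(TMS-oxy)cyclohex-2-ene | CC1=CC[C@](O[Si](C)(C)C)(C(C)C)C[C@@H]1O[Si](C)(C)C(C)(C)C | intermediate
7 | ozonide (1,2,4-trioxolane) of 6 | CC12OOC(O1)C[C@](O[Si](C)(C)C)(C(C)C)C[C@@H]2O[Si](C)(C)C(C)(C)C | intermediate (not isolated)
8 | (3S,5S)-5-(TBS-oxy)-6-oxo-3-(propan-2-yl)-3-(TMS-oxy)heptanal | CC(=O)[C@@H](O[Si](C)(C)C(C)(C)C)C[C@@](O[Si](C)(C)C)(C(C)C)CC=O | intermediate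
9 | aldol adduct, 2-hydroxy-2-methylcyclopentane-1-carbaldehyde bearing 3-OTBS, 5-isopropyl and 5-OTMS (new centres unassigned) | CC1(O)C(C=O)[C@](O[Si](C)(C)C)(C(C)C)C[C@@H]1O[Si](C)(C)C(C)(C)C | intermediate (not isolated)
10 | (3S,5R)-3-(TBS-oxy)-2-methyl-5-(propan-2-yl)-5-(TMS-oxy)cyclopent-1-ene-1-carbaldehyde | CC1=C(C=O)[C@](O[Si](C)(C)C)(C(C)C)C[C@@H]1O[Si](C)(C)C(C)(C)C | intermediate
11 | 3-bromobut-1-yne (racemic) | CC(Br)C#C | starting material
12 | TMS-protected propargylation adduct of 10 (C6/C8 epimers) | C#CC(C)C(O)C1=C(C)[C@@H](O[Si](C)(C)C(C)(C)C)C[C@@]1(O[Si](C)(C)C)C(C)C | intermediate (not isolated)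
13 | 1-[(3S,5R)-3-(TBS-oxy)-5-hydroxy-2-methyl-5-(propan-2-yl)cyclopent-1-en-1-yl]-2-methylbut-3-yn-1-ol (C6/C8 epimers) | C#CC(C)C(O)C1=C(C)[C@@H](O[Si](C)(C)C(C)(C)C)C[C@@]1(O)C(C)C | intermediate
14 | 1-[(3S,5R)-3-(TBS-oxy)-5-hydroxy-2-methyl-5-(propan-2-yl)cyclopent-1-en-1-yl]-2-methylbut-3-yn-1-one (C8 epimers) | C#CC(C)C(=O)C1=C(C)[C@@H](O[Si](C)(C)C(C)(C)C)C[C@@]1(O)C(C)C | intermediate
15 | diisopropylsilyl bis(trifluoromethanesulfonate) | CC(C)[Si](OS(=O)(=O)C(F)(F)F)(OS(=O)(=O)C(F)(F)F)C(C)C | starting material
16 | O4-[diisopropyl(triflyloxy)silyl] ether of 14 | C#CC(C)C(=O)C1=C(C)[C@@H](O[Si](C)(C)C(C)(C)C)C[C@@]1(O[Si](C(C)C)(C(C)C)OS(=O)(=O)C(F)(F)F)C(C)C | intermediate (not isolated)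
17 | cyclic O4,O6-diisopropylsilylene enol ether, C6=C8 with methyl cis to O6 and ethynyl cis to C5, 2α-OTBS, C1=C5 | CC(C)(C)[Si](C)(C)O[C@H]1C[C@]2(C(C)C)O[Si](C(C)C)(C(C)C)O/C(=C(\C)C#C)C2=C1C | intermediate
18 | cyclic O4,O6-diisopropylsilylene trienol ether, as 17 with vinyl in place of ethynyl | CC(C)(C)[Si](C)(C)O[C@H]1C[C@]2(C(C)C)O[Si](C(C)C)(C(C)C)O/C(=C(\C)C=C)C2=C1C | intermediate (key-step precursor)
19 | diiodomethane | ICI | starting material
20 | 1-siloxy-cis-divinylcyclopropane (C7 on the β face; cyclopentenyl and vinyl cis) | CC(C)(C)[Si](C)(C)O[C@H]1C[C@]2(C(C)C)O[Si](C(C)C)(C(C)C)O[C@]3(C[C@]3(C)C=C)C2=C1C | intermediate (not isolated)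
21 | hydroazulene C5=C6 O4,O6-diisopropylsilylene enol ether, 2α-OTBS, C1 methyl β, C8=C9 | CC(C)(C)[Si](C)(C)O[C@H]1C[C@]2(C(C)C)O[Si](C(C)C)(C(C)C)OC3=C2[C@@]1(C)CC=C(C)C3 | intermediate (key-step product)
22 | 2α-TBS-oxy-4β-hydroxydauc-8-en-6-one, C5 epimers | CC(C)(C)[Si](C)(C)O[C@H]1C[C@@](O)(C(C)C)C2C(=O)CC(C)=CC[C@@]12C | intermediate
23 | dilithium 4-alkoxide 6,7-dienolate of 24 | CC(C)(C)[Si](C)(C)O[C@H]1C[C@@]([O-])(C(C)C)[C@@H]2C([O-])=CC(C)=CC[C@@]12C.[Li+].[Li+] | intermediate (not isolated)
24 | 2α-TBS-oxy-4β-hydroxy-5α-H-dauc-8-en-6-one | CC(C)(C)[Si](C)(C)O[C@H]1C[C@@](O)(C(C)C)[C@@H]2C(=O)CC(C)=CC[C@@]12C | intermediate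
25 | 2α-TBS-oxydauc-8-ene-4β,6α-diol | CC(C)(C)[Si](C)(C)O[C@H]1C[C@@](O)(C(C)C)[C@@H]2[C@@H](O)CC(C)=CC[C@@]12C | intermediate
26 | 4-acetoxybenzoyl chloride | CC(=O)Oc1ccc(cc1)C(Cl)=O | starting material
27 | 6α-(4-acetoxybenzoyloxy)-2α-TBS-oxydauc-8-en-4β-ol | CC(C)(C)[Si](C)(C)O[C@H]1C[C@@](O)(C(C)C)[C@@H]2[C@@H](OC(=O)c3ccc(OC(C)=O)cc3)CC(C)=CC[C@@]12C | intermediate
28 | 6α-(4-acetoxybenzoyloxy)dauc-8-ene-2α,4β-diol | O[C@H]1C[C@@](O)(C(C)C)[C@@H]2[C@@H](OC(=O)c3ccc(OC(C)=O)cc3)CC(C)=CC[C@@]12C | intermediate
29 | acetic anhydride | CC(=O)OC(C)=O | starting material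
30 | 2α-acetoxy-6α-(4-acetoxybenzoyloxy)dauc-8-en-4β-ol | CC(=O)O[C@H]1C[C@@](O)(C(C)C)[C@@H]2[C@@H](OC(=O)c3ccc(OC(C)=O)cc3)CC(C)=CC[C@@]12C | intermediate
31 | CNP0275279.1, (1R,2S,4R,5S,6S)-2α-acetoxy-6α-(4-hydroxybenzoyloxy)dauc-8-en-4β-ol | CC(=O)O[C@H]1C[C@@](O)(C(C)C)[C@@H]2[C@@H](OC(=O)c3ccc(O)cc3)CC(C)=CC[C@@]12C | target

**Step count and risks**

Total steps: 18. Longest linear sequence: 18 steps, from 1 to 31.

Most likely to fail:

Step 11. Methylene may be delivered to the wrong face of the enol ether, or to the vinyl group or the product enol ether. Zinc iodide may also open the siloxycyclopropane while the shift to the fully substituted C1, syn to the C2 silyloxy group, is slow. Fallback: separate carbene transfer from rearrangement. Setting out from enyne 17, Et2Zn/CH2I2 (PhMe, 0 °C) meets a single electron-rich alkene and should give the ethynyl siloxycyclopropane F1, whose diastereomers can be separated because nothing rearranges yet. After removal of zinc salts, Lindlar semihydrogenation creates the second vinyl group only then, giving 20 under neutral conditions; gentle warming in PhMe rearranges it and the route is rejoined at 21.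

Step 13. Proton exchange at the hindered C5 may be slow, the transient alkoxide–ketone may fragment by retro-aldol, or the dienolate may be protonated at its γ-carbon on quench so that the alkene moves into conjugation. Fallback: equilibrate C5 in the neutral, still tethered series. Setting out from 21 (step 12 is bypassed), heating with catalytic triethylammonium triflate (DMF, 80 °C) should equilibrate the silyl enol ether by reversible C-protonation toward the conjugated C6=C7 dienol ether F2. In F2, C5 should carry hydrogen on the α face, because only that epimer keeps the dioxasilinane cis-fused to the cyclopentane and C6 away from the isopropyl group. TBAF/AcOH at −78 °C then cleaves the tether and protonates the dienolate at C7, rejoining the route at 24.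

Step 9. The alkynyl ketone may isomerise to the allenyl ketone before the enol is trapped, or ethynyl and methyl may be poorly differentiated so that the enol ether geometry is mixed. Fallback: set the geometry by γ-deprotonation of a conjugated enone. Setting out from aldehyde 10, (E)-but-2-en-2-yllithium (from (E)-2-bromobut-2-ene and t-BuLi, THF, −78 °C) adds to give the TMS-protected dienyl carbinol F3. Methanolysis (K2CO3, MeOH) gives the diol F4, and MnO2 gives the cross-conjugated tiglyl dienone F5. iPr2Si(OTf)2/Et3N then ties O4 to the carbonyl oxygen and removes a C10 hydrogen from the s-trans enone, which places O6 cis to the C8 methyl. This gives trienol ether 18 directly, so step 10 is skipped and the route is rejoined at 18.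

**Further compounds**

F1 | step 11 | ethynyl siloxycyclopropane (20 with ethynyl in place of vinyl) | CC(C)(C)[Si](C)(C)O[C@H]1C[C@]2(C(C)C)O[Si](C(C)C)(C(C)C)O[C@]3(C[C@]3(C)C#C)C2=C1C
F2 | step 13 | O4,O6-diisopropylsilylene C6=C7 dienol ether, 5α-H, 2α-OTBS | CC(C)(C)[Si](C)(C)O[C@H]1C[C@]2(C(C)C)O[Si](C(C)C)(C(C)C)OC3=CC(C)=CC[C@]1(C)[C@H]23
F3 | step 9 | TMS-protected (E)-2-methylbut-2-enyl carbinol from 10 (C6 epimers) | C/C=C(\C)C(O)C1=C(C)[C@@H](O[Si](C)(C)C(C)(C)C)C[C@@]1(O[Si](C)(C)C)C(C)C
F4 | step 9 | (E)-2-methylbut-2-enyl carbinol diol (C6 epimers) | C/C=C(\C)C(O)C1=C(C)[C@@H](O[Si](C)(C)C(C)(C)C)C[C@@]1(O)C(C)C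
F5 | step 9 | cross-conjugated tiglyl dienone | C/C=C(\C)C(=O)C1=C(C)[C@@H](O[Si](C)(C)C(C)(C)C)C[C@@]1(O)C(C)C
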